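**Plan**
- The two MOM acetals come off last. Before that, the retrosynthesis cuts the C5–CH2 bond of the arylethyl chain and the C6–CO2Me bond of ring A in one operation, leading back to a chromene C5–C6 aryne, an arylethyl Grignard reagent and methyl chloroformate.
- Enabling feature: C5 and C6 of the chromene are neighbours and C6 lies next to the C7 oxygen. A 7-alkoxy-5,6-aryne therefore takes the carbon nucleophile at C5 (distal to oxygen) and leaves the metal, hence the ester, at C6 (proximal).
- The aryne precursor is a 6-fluoro-7-(methoxymethoxy)-8-prenylchromene whose only ring C–H is C5. Fluorine is preferred to chlorine because the ortho-fluoroaryllithium persists at −78 °C, so the base is spent before the Grignard reagent is added and LiF is lost only on warming.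
- Forward: 4-fluororesorcinol is prenylated between its oxygens by directed metalation, the pyran ring (the only ring made) is closed with 3-methylbut-2-enal, and the phenol is capped. The arylethyl chain and the ester are then joined to ring A in step 8, and acid unmasks both phenols.
- The target has no stereocentre and neither trisubstituted alkene carries a geometric descriptor, so no stereocontrol is needed.

Key step: step 8

Remark: 4-fluororesorcinol and 4-(2-bromoethyl)phenol are taken as purchased materials.

**Step 1**
Reactants: 1 4-fluororesorcinol (4-fluorobenzene-1,3-diol)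
Product: 2 1-fluoro-2,4-bis(methoxymethoxy)benzene
Conditions: NaH (2.4 equiv), MOMCl (2.4 equiv), DMF, 0 °C → rt
Reagents that add atoms: chloromethyl methyl ether (MOMCl), COCCl
Why: Williamson-type O-alkylation of the bis-phenoxide installs two acetal groups that direct lithiation and withstand organolithium reagents.

**Step 2**
Reactants: 2 1-fluoro-2,4-bis(methoxymethoxy)benzene; 3 1-bromo-3-methylbut-2-ene (prenyl bromide)
Product: 5 1-fluoro-2,4-bis(methoxymethoxy)-3-(3-methylbut-2-en-1-yl)benzene, via aryllithium 4 (not isolated)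
Conditions: n-BuLi (1.1 equiv), THF, −20 °C, 1 h; CuI (10 mol %), 3 (1.3 equiv), −20 °C → rt
Reagents that add atoms: none
Why: Directed ortho-metalation takes the C–H between the two OMOM groups, the aryllithium 4 is meta to fluorine and cannot lose LiF, and copper-catalysed allylic substitution at the unhindered CH2 terminus of 3 should give the linear prenyl arene.

**Step 3**
Reactants: 5 1-fluoro-2,4-bis(methoxymethoxy)-3-(3-methylbut-2-en-1-yl)benzene
Product: 6 4-fluoro-2-(3-methylbut-2-en-1-yl)benzene-1,3-diol
Conditions: HCl (3 M aq), MeOH, 40 °C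
Reagents that add atoms: none
Why: Acid-catalysed methanolysis of the aryl MOM acetals (transacetalisation to dimethoxymethane) should free both phenols under conditions mild enough to spare the trisubstituted alkene.

**Step 4**
Reactants: 6 4-fluoro-2-(3-methylbut-2-en-1-yl)benzene-1,3-diol; 7 3-methylbut-2-enal
Product: 9 6-fluoro-2,2-dimethyl-8-(3-methylbut-2-en-1-yl)-2H-chromen-7-ol, via ortho-quinone methide 8 (not isolated)
Conditions: 7 (2 equiv), ethylenediammonium diacetate (10 mol %), toluene, 110 °C
Reagents that add atoms: none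
Why: Knoevenagel-type condensation at the only free activated ring carbon (ortho to one OH, para to the other) gives ortho-quinone methide 8, which closes by oxa-6π electrocyclisation (formal [3+3] chromene annulation); the hydroxyl flanked by fluorine and prenyl has no free ortho carbon and remains as the C7 phenol.

**Step 5**
Reactants: 9 6-fluoro-2,2-dimethyl-8-(3-methylbut-2-en-1-yl)-2H-chromen-7-ol
Product: 10 6-fluoro-7-(methoxymethoxy)-2,2-dimethyl-8-(3-methylbut-2-en-1-yl)-2H-chromene
Conditions: NaH (1.3 equiv), MOMCl (1.3 equiv), THF, 0 °C → rt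
Reagents that add atoms: chloromethyl methyl ether (MOMCl), COCCl
Why: Williamson-type MOM protection of the remaining phenol supplies the C7 alkoxy group that later polarises the aryne and leaves C5–H as the only ring proton.

**Step 6**
Reactants: 11 4-(2-bromoethyl)phenol
Product: 12 1-(2-bromoethyl)-4-(methoxymethoxy)benzene
Conditions: MOMCl (1.3 equiv), iPr2NEt (1.5 equiv), CH2Cl2, 0 °C → rt
Reagents that add atoms: chloromethyl methyl ether (MOMCl), COCCl
Why: MOM protection under amine base is chemoselective, because the chloromethyl ether is far more electrophilic than the primary alkyl bromide, which stays intact.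

**Step 7**
Reactants: 12 1-(2-bromoethyl)-4-(methoxymethoxy)benzene
Product: 13 {2-[4-(methoxymethoxy)phenyl]ethyl}magnesium bromide (THF solution, titrated)
Conditions: Mg turnings (I2 crystal), THF, rt → 40 °C, slow addition of 12
Reagents that add atoms: magnesium, [Mg]
Why: Grignard formation by insertion of magnesium into the primary C–Br bond; the aryl MOM ether is inert to the reagent and slow addition limits Wurtz coupling.

**Step 8**
Reactants: 10 6-fluoro-7-(methoxymethoxy)-2,2-dimethyl-8-(3-methylbut-2-en-1-yl)-2H-chromene; 13 {2-[4-(methoxymethoxy)phenyl]ethyl}magnesium bromide; 14 methyl chloroformate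
Product: 18 methyl 7-(methoxymethoxy)-5-{2-[4-(methoxymethoxy)phenyl]ethyl}-2,2-dimethyl-8-(3-methylbut-2-en-1-yl)-2H-chromene-6-carboxylate, via 5-lithio fluoride 15 (not isolated), via chromene aryne 16 (not isolated), via C6 arylmagnesium bromide 17 (not isolated)
Conditions: s-BuLi (1.2 equiv), THF, −78 °C, 1.5 h; 13 (3 equiv), −78 °C → rt; 14 (6 equiv), −78 → 0 °C
Reagents that add atoms: none
Why: sec-BuLi removes the only ring proton, C5–H, which the adjacent fluorine makes acidic, and the ortho-fluoroaryllithium 15 is stable at −78 °C, so no base is left when 13 is added. On warming, 15 loses LiF to the C5–C6 aryne 16; the inductive pull of the C7 acetal oxygen polarises the triple bond, so the primary alkyl group of 13 adds at C5 (distal) and magnesium ends on C6, where the MOM oxygens can chelate it (17). 17 is then acylated by methyl chloroformate, and the new ester, flanked by two ortho substituents, is shielded from a second addition. The closest known reaction type is the three-component coupling of a 3-alkoxybenzyne, generated from a lithiated fluoroarene, with a Grignard reagent and a carbon electrophile. No ring is closed and no stereocentre is created. The step needs metalation at C5 rather than at the benzylic, allylic CH2 of the prenyl group (secured by fluorine activation of an sp2 C–H and by the crowded position of that CH2 between two ortho oxygens) and distal addition to the aryne (secured by the C7 oxygen).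

**Step 9**
Reactants: 18 methyl 7-(methoxymethoxy)-5-{2-[4-(methoxymethoxy)phenyl]ethyl}-2,2-dimethyl-8-(3-methylbut-2-en-1-yl)-2H-chromene-6-carboxylate
Product: 19 methyl 7-hydroxy-5-[2-(4-hydroxyphenyl)ethyl]-2,2-dimethyl-8-(3-methylbut-2-en-1-yl)-2H-chromene-6-carboxylate
Conditions: HCl (3 M aq), MeOH, 40 °C
Reagents that add atoms: none
Why: Acid-catalysed methanolysis of both MOM acetals; the methyl ester is degenerate in methanol, and the freed C7 phenol is hydrogen-bonded to the ester carbonyl, which should temper its addition to the neighbouring prenyl alkene.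

**Compound list**
1 | 4-fluororesorcinol (4-fluorobenzene-1,3-diol) | Oc1ccc(F)c(O)c1 | starting material
2 | 1-fluoro-2,4-bis(methoxymethoxy)benzene | COCOc1ccc(F)c(OCOC)c1 | intermediate
3 | 1-bromo-3-methylbut-2-ene | CC(C)=CCBr | starting material
4 | [3-fluoro-2,6-bis(methoxymethoxy)phenyl]lithium | [Li]c1c(OCOC)ccc(F)c1OCOC | intermediate
5 | 1-fluoro-2,4-bis(methoxymethoxy)-3-(3-methylbut-2-en-1-yl)benzene | COCOc1ccc(F)c(OCOC)c1CC=C(C)C | intermediate
6 | 4-fluoro-2-(3-methylbut-2-en-1-yl)benzene-1,3-diol | Oc1ccc(F)c(O)c1CC=C(C)C | intermediate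
7 | 3-methylbut-2-enal | CC(C)=CC=O | starting material
8 | 4-fluoro-3-hydroxy-6-(3-methylbut-2-en-1-ylidene)-2-(3-methylbut-2-en-1-yl)cyclohexa-2,4-dien-1-one (ortho-quinone methide) | O=C1C(=CC=C(C)C)C=C(F)C(O)=C1CC=C(C)C | intermediate
9 | 6-fluoro-2,2-dimethyl-8-(3-methylbut-2-en-1-yl)-2H-chromen-7-ol | CC(C)=CCc1c(O)c(F)cc2C=CC(C)(C)Oc12 | intermediate
10 | 6-fluoro-7-(methoxymethoxy)-2,2-dimethyl-8-(3-methylbut-2-en-1-yl)-2H-chromene | COCOc1c(F)cc2C=CC(C)(C)Oc2c1CC=C(C)C | intermediate
11 | 4-(2-bromoethyl)phenol | Oc1ccc(CCBr)cc1 | starting material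
12 | 1-(2-bromoethyl)-4-(methoxymethoxy)benzene | COCOc1ccc(CCBr)cc1 | intermediate
13 | {2-[4-(methoxymethoxy)phenyl]ethyl}magnesium bromide | COCOc1ccc(CC[Mg]Br)cc1 | intermediate
14 | methyl chloroformate | COC(=O)Cl | starting material
15 | [6-fluoro-7-(methoxymethoxy)-2,2-dimethyl-8-(3-methylbut-2-en-1-yl)-2H-chromen-5-yl]lithium | COCOc1c(F)c([Li])c2C=CC(C)(C)Oc2c1CC=C(C)C | intermediate
16 | 5,6-didehydro-7-(methoxymethoxy)-2,2-dimethyl-8-(3-methylbut-2-en-1-yl)-2H-chromene (C5–C6 aryne) | COCOC1=C(CC=C(C)C)C2=C(C=CC(C)(C)O2)C#C1 | intermediate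
17 | {7-(methoxymethoxy)-5-{2-[4-(methoxymethoxy)phenyl]ethyl}-2,2-dimethyl-8-(3-methylbut-2-en-1-yl)-2H-chromen-6-yl}magnesium bromide | COCOc1c([Mg]Br)c(CCc2ccc(OCOC)cc2)c2C=CC(C)(C)Oc2c1CC=C(C)C | intermediate
18 | methyl 7-(methoxymethoxy)-5-{2-[4-(methoxymethoxy)phenyl]ethyl}-2,2-dimethyl-8-(3-methylbut-2-en-1-yl)-2H-chromene-6-carboxylate | COC(=O)c1c(OCOC)c(CC=C(C)C)c2OC(C)(C)C=Cc2c1CCc1ccc(OCOC)cc1 | intermediate
19 | methyl 7-hydroxy-5-[2-(4-hydroxyphenyl)ethyl]-2,2-dimethyl-8-(3-methylbut-2-en-1-yl)-2H-chromene-6-carboxylate | COC(=O)c1c(O)c(CC=C(C)C)c2c(c1CCc1ccc(O)cc1)C=CC(C)(C)O2 | target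

**Count**
Total steps: 9. Longest linear sequence: 7 (steps 1, 2, 3, 4, 5, 8, 9).

**Steps most likely to fail**

1. Step 8. Three organometallic events must follow one another in one flask. Metalation may drift from C5 to the benzylic, allylic CH2 of the prenyl group. At the close, the crowded C6 arylmagnesium must win methyl chloroformate against the unreacted alkyl Grignard reagent; if it does not, it is protonated on work-up and the ester carbon is lost. The fallback covers this last stage only; it does not help if metalation goes to the wrong site. Fallback (from 10 and 13, back at 18): the ester bond is made in a separate palladium-catalysed step. Lithiation, LiF loss and carbomagnesiation are run as before to 17, which is quenched with I2 instead of 14. This should give the aryl iodide 6-iodo-7-(methoxymethoxy)-5-{2-[4-(methoxymethoxy)phenyl]ethyl}-2,2-dimethyl-8-(3-methylbut-2-en-1-yl)-2H-chromene F1, which can be purified from the by-products of the excess Grignard reagent. Methoxycarbonylation of F1 (Pd(OAc)2, Xantphos, CO 1 atm, MeOH, Et3N, DMF, 70 °C) then returns to the route at 18.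

2. Step 9. Protic acid meets a freshly released phenol beside a prenyl group and an electron-rich chromene, so acid-induced cyclisation of the prenyl chain onto the C7 oxygen, or alkene hydration, may compete with acetal cleavage. Fallback (from 9, back at 19): the C7 oxygen is carried as a methyl ether, so that the phenol beside the prenyl group is released by chelation-controlled Lewis-acid demethylation and never meets protic acid. 9 is methylated (MeI, K2CO3, acetone) to 6-fluoro-7-methoxy-2,2-dimethyl-8-(3-methylbut-2-en-1-yl)-2H-chromene F2. The operations of step 8 then lead through the 5-lithio compound F3, the aryne F4 and the arylmagnesium bromide F5 to methyl 7-methoxy-5-{2-[4-(methoxymethoxy)phenyl]ethyl}-2,2-dimethyl-8-(3-methylbut-2-en-1-yl)-2H-chromene-6-carboxylate F6. HCl in MeOH removes the remote MOM group while C7 is still methylated, giving methyl 5-[2-(4-hydroxyphenyl)ethyl]-7-methoxy-2,2-dimethyl-8-(3-methylbut-2-en-1-yl)-2H-chromene-6-carboxylate F7. MgI2 etherate (toluene, 80 °C) then cleaves the methyl ether held between the ester carbonyl and magnesium to give 19.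

3. Step 2. Allylic transposition during C-prenylation (attack at the dimethyl-substituted terminus) or incomplete alkylation of the hindered aryllithium would erode the supply of 5. Fallback (from 2, back at 5): the aryllithium 4 is generated as before and trapped with allyl bromide, for which both modes of substitution give the same product, 1-fluoro-2,4-bis(methoxymethoxy)-3-(prop-2-en-1-yl)benzene F8. Olefin cross-metathesis of F8 with excess 2-methylbut-2-ene (second-generation Grubbs catalyst, RuCl2(=CHPh)(PCy3)(H2IMes), CH2Cl2, 40 °C) then installs the trisubstituted alkene and returns to the route at 5.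

**Further compounds**
F1 | step 8 | 6-iodo-7-(methoxymethoxy)-5-{2-[4-(methoxymethoxy)phenyl]ethyl}-2,2-dimethyl-8-(3-methylbut-2-en-1-yl)-2H-chromene | COCOc1c(I)c(CCc2ccc(OCOC)cc2)c2C=CC(C)(C)Oc2c1CC=C(C)C
F2 | step 9 | 6-fluoro-7-methoxy-2,2-dimethyl-8-(3-methylbut-2-en-1-yl)-2H-chromene | COc1c(F)cc2C=CC(C)(C)Oc2c1CC=C(C)C
F3 | step 9 | [6-fluoro-7-methoxy-2,2-dimethyl-8-(3-methylbut-2-en-1-yl)-2H-chromen-5-yl]lithium | COc1c(F)c([Li])c2C=CC(C)(C)Oc2c1CC=C(C)C
F4 | step 9 | 5,6-didehydro-7-methoxy-2,2-dimethyl-8-(3-methylbut-2-en-1-yl)-2H-chromene | COC1=C(CC=C(C)C)C2=C(C=CC(C)(C)O2)C#C1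
F5 | step 9 | {7-methoxy-5-{2-[4-(methoxymethoxy)phenyl]ethyl}-2,2-dimethyl-8-(3-methylbut-2-en-1-yl)-2H-chromen-6-yl}magnesium bromide | COc1c([Mg]Br)c(CCc2ccc(OCOC)cc2)c2C=CC(C)(C)Oc2c1CC=C(C)C
F6 | step 9 | methyl 7-methoxy-5-{2-[4-(methoxymethoxy)phenyl]ethyl}-2,2-dimethyl-8-(3-methylbut-2-en-1-yl)-2H-chromene-6-carboxylate | COC(=O)c1c(OC)c(CC=C(C)C)c2OC(C)(C)C=Cc2c1CCc1ccc(OCOC)cc1
F7 | step 9 | methyl 5-[2-(4-hydroxyphenyl)ethyl]-7-methoxy-2,2-dimethyl-8-(3-methylbut-2-en-1-yl)-2H-chromene-6-carboxylate | COC(=O)c1c(OC)c(CC=C(C)C)c2OC(C)(C)C=Cc2c1CCc1ccc(O)cc1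
F8 | step 2 | 1-fluoro-2,4-bis(methoxymethoxy)-3-(prop-2-en-1-yl)benzene | COCOc1ccc(F)c(OCOC)c1CC=C
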